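## Structural features

The target is a cyclohex-4-ene (C1–C6) cis-fused along C1–C6 to an oxirane. C1 is quaternary and carries the benzoyloxymethyl carbon C7, C2 carries a benzoate, C3 a free hydroxyl, and C4=C5 is the only alkene. The four stereocentres C6, C1, C2 and C3 are contiguous, with configuration (1S,2R,3R,6S). Re-reading the SMILES shows that the oxirane oxygen, O2 and O3 all lie on one face of the carbocycle and C7 on the other. The fragile elements are the vinyl oxirane (acid, SN2′-type opening), the cis hydroxy/benzoate pair at C3/C2 (base-induced acyl shift), and every cyclohexadiene intermediate on the way, which can aromatise by loss of water or benzoic acid. The real difficulty is twofold: O2 and O3 are both secondary and cis yet must end up differently substituted, and the oxirane must be placed on the more crowded face, cis to O2. The key step uses the fact that C3–O and C6 stand 1,4 across the C4=C5 alkene, so that O–C3–C4=C5–C6 is a masked furan. A 7-oxabicyclo[2.2.1]heptene built from furan and a β-acyloxyacrolein (C1, C2, C7) therefore holds O3 and O2 cis and chemically distinct (bridge ether versus ester). Later fission of the C6–O bridge bond releases O3 and creates the C1=C6 alkene that is to be epoxidised.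

## Logic of the disconnections

13 to 12: the O3–Si bond is cut. The C3 hydroxyl has to stay masked while O2 and O7 are acylated and while the oxirane is made, since a free allylic O3–H would steer an oxidant to C4=C5. The gain is that no free hydroxyl sits next to an ester until the last step. The forward step must unmask O3 without base (acyl shift) and without strong acid (vinyl oxirane).

12 to 11 and 4: both ester C–O bonds (at O7 and O2) are cut together, since the two acyl groups are identical. This leads back to a diol whose O2–H is the element that controls the oxirane face. The forward step must acylate a hindered secondary hydroxyl beside a quaternary oxirane carbon without epoxide migration.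

11 to 10: the C1–O and C6–O bonds of the oxirane are cut. A cis relation between an oxirane and a neighbouring ring hydroxyl is the normal result of hydroxyl-directed epoxidation, so two stereocentres are traded for a diene diol. The forward step must choose C1=C6 over C4=C5 and the face syn to O2.

10 to 9: C7 is returned to the aldehyde level and the acyl group is put back on O2. 9 is what the bridge opening delivers, and one hydride reagent can reduce the aldehyde and unmask O2 in the same operation. The forward step must be a clean 1,2-reduction with no silyl shift and no aromatisation.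

9 to 7 (through 8): the C6–O bond is re-formed, the silyl group removed and C1–H restored. O3 is a β-leaving group with respect to the formyl-bearing C1 (retro-oxa-Michael relation). The gain is a strained bicycle in which O2 and O3 are cis by construction and differently bound. The forward step must break C6–O faster than C2–O, and must silylate O3 as it leaves so that no alkoxide ever sits next to the cis benzoate.

7 to 5 and 6: C1–C6 and C2–C3 are cut, the [4+2] retron. Four stereocentres and two rings fall back to two flat, achiral partners. The forward step needs endo-formyl/exo-benzoate selectivity, facial control by a chiral Lewis acid, and kinetic control, because the adduct can revert.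

5 to 3 and 4: the O–acyl bond is cut. The forward step needs O- rather than C-acylation of an ambident anion, and E geometry.

3 to 1 (through 2): the two carbonyl groups are traced back to two acetals, which only need hydrolysis and neutralisation.

## Other disconnections considered

Alternative 1: The cut is C1–C6 together with C6–O. In the forward sense the (Z)-allyl sulfonium salt A1, a 2,2-dimethyl-1,3-dioxan-5-one carrying the C3–C6 chain, would be deprotonated by Cs2CO3. The ylide carbon C6 would add to the C1 ketone and the resulting alkoxide would displace the sulfide at C6, closing the carbocycle and the oxirane in one event to give A2.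
- In favour: ring and oxirane arise together without any oxidation step and without cyclohexadiene intermediates, so the aromatisation hazard of the chosen plan is absent. On this point the alternative is the better one.
- Also in favour: the acetonide spans O7 and O2, exactly the two oxygens that end as benzoates, which maps onto the target at least as well as the remove-and-reinstall benzoate tactic of the chosen plan.
- Against: C2 is α to the ketone and can epimerise under carbonate; the allyl ylide is ambident (α/γ attack, sigmatropic shift); the Z geometry must survive; and the face of carbonyl attack, which fixes the oxirane relative to O2, is not obviously biased the right way.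
- Against: A1 itself needs a multistep asymmetric synthesis, and after A2 the acetonide must be hydrolysed with acid in the presence of the vinyl oxirane.
- Comparison: the alternative sets C2 and C3 before the key step and C1 and C6 in it, whereas the chosen plan sets all four in or directly after a single cycloaddition from two commercial achiral compounds. Mechanistically the ylide annulation has more competing pathways than a Diels–Alder reaction. In step count the alternative is expected to be longer.

Alternative 2: The cut is C1–C2 and C3–C4. Pyrone A3 and dioxole A4 would combine under Cu(OTf)2 and a chiral tert-butyl bis(oxazoline) ligand in an inverse-demand cycloaddition to a bridged lactone, which on warming would lose CO2 to give diene A5.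
- In favour: the whole carbon skeleton, the diene, C7 at the ester level and the cis O2/O3 pair would be reached in one or two operations by asymmetric catalysis. This is fewer steps to the diene stage than the chosen plan, which is a point in the alternative's favour; as a catalytic asymmetric cycloaddition it stands equal in kind.
- Against: O2 and O3 are locked in one acetonide, so the differentiation that the target demands is lost. After deprotection a cis diol would have to be monoacylated at the more hindered O2.
- Against: the acetonide shields the very face on which the oxirane is needed, and once it is removed the free O3–H would direct an oxidant to C4=C5.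
- Against: thermal CO2 loss is close to conditions under which such dienes aromatise.
- Comparison: the alternative is stronger on convergence and length up to the diene. The chosen plan is stronger on the decisive structural issue, since O2 and O3 are distinguishable from the moment the ring is made, and on having a hydroxyl in the right place to direct the epoxidation.

Alternative 3: The cut is three C–O bonds (C2–O, C1–O, C6–O) on a carbocycle taken from the chiral pool. Allylic alcohol A7, made from shikimic acid A6 by inversion at C3, ester reduction, benzoylation at O7 and silylation of O4/O5, would be photooxygenated (tetraphenylporphyrin, O2, light) in the presence of Ti(OiPr)4. The hydroxyl-directed ene reaction would place a hydroperoxide on C2 cis to O3 and shift the alkene to C1=C6, and titanium-mediated oxygen transfer would close the oxirane cis to O2, giving A8.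
- In favour: the absolute configuration comes from A6 with no asymmetric catalysis, and the all-cis triad oxirane/O2/O3 would be installed under substrate control in one flask. On both counts the alternative is equal or better than the chosen plan.
- Against: the route to A7 is long, and the ene reaction can abstract hydrogen at C6, C7 or C3.
- Against: A8 still has O2–H and O3–H free and cis, so selective benzoylation at O2 is unsolved.
- Against: the trans-4,5-bis(silyloxy) unit must be converted into the C4=C5 alkene by diol deoxygenation in the presence of an oxirane and esters.
- Comparison: the chosen plan obtains C4=C5 directly from 6 and differentiates O2 from O3 by construction. The alternative is surer about absolute stereochemistry but is expected to need roughly twice as many steps.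

Key step: step 3

Assumption: the enal is taken to bind the boron catalyst through the formyl oxygen with the formyl C–H···O contact usual for aldehydes, which makes the (S)-catalyst the one that leaves the Cα-Re face open; if the other binding mode prevailed, the (R)-catalyst would be used.

## Route

Step 1
Reactants: 1 1,1,3,3-tetramethoxypropane
Product: 3 sodium (E)-3-oxoprop-1-en-1-olate, via malonaldehyde 2 (not isolated)
Conditions: aq. HCl (cat.), H2O, 40 °C; then NaOH (1.0 equiv), 0 °C; evaporate, triturate with acetone
Reagents that add atoms: water, O; sodium hydroxide, [Na+].[OH-]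
Why: Acid-catalysed hydrolysis of both acetals gives malonaldehyde, a vinylogous carboxylic acid, which NaOH converts into its stable crystalline enolate salt (acetal hydrolysis followed by an acid–base reaction).

Step 2
Reactants: 3 sodium (E)-3-oxoprop-1-en-1-olate; 4 benzoyl chloride
Product: 5 (E)-3-(benzoyloxy)acrolein
Conditions: BzCl (1.0 equiv), THF (suspension), 0 °C → rt; filter, crystallise
Reagents that add atoms: benzoyl chloride (compound 4), O=C(Cl)c1ccccc1
Why: O-acylation of the ambident enolate by the hard acyl chloride (anhydrous Schotten–Baumann-type acylation); the extended anion and the conjugated product both favour the E isomer.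

Step 3
Reactants: 5 (E)-3-(benzoyloxy)acrolein; 6 furan
Product: 7 (1R,2S,3R,4S)-3-formyl-7-oxabicyclo[2.2.1]hept-5-en-2-yl benzoate (formyl endo, benzoate exo)
Conditions: (S)-3,3-diphenyl-1-(o-tolyl)tetrahydro-1H,3H-pyrrolo[1,2-c][1,3,2]oxazaborole (20 mol %), Tf2NH (20 mol %), 6 (8 equiv), CH2Cl2, −78 °C; Et3N quench at −78 °C; crude product kept cold and used at once
Reagents that add atoms: none
Why: The cationic boron binds the formyl oxygen anti to the vinyl group, lowers the LUMO of the s-trans enal, and furan adds in a concerted, asynchronous, suprafacial [4+2] cycloaddition that forms C1–C6 and C2–C3 (catalytic asymmetric Diels–Alder reaction). The closest known reactions are oxazaborolidinium-catalysed cycloadditions of furan with acrylates and of dienes with enals, and chiral boron Lewis acid catalysed furan/α-haloacrolein cycloadditions. The carbocycle C1–C6 closes by this intermolecular [4+2] union, and the oxolane ring O–C3–C2–C1–C6 is closed by the same two bonds because the furan oxygen already spans C3 and C6. C1 and C2 come out trans because the E geometry of 5 is transferred suprafacially. C3 and C6 are set relative to them by the endo preference of the Lewis-acid-bound formyl group, which leaves the benzoate exo, that is syn to the oxygen bridge and hence cis to the future O3. The absolute sense is set by the catalyst, whose phenyl group covers one face of the bound enal so that furan should add to the Cα-Re face. The step needs cycloaddition to win over conjugate addition–elimination of furan at the acyloxy-bearing carbon, endo over exo, and retention of the kinetic adduct. The weakly donating acyloxy group (which keeps the enal electrophilic), the formyl oxygen as the most basic site, low temperature, excess furan and the cold basic quench serve these needs.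

Step 4
Reactants: 7 (1R,2S,3R,4S)-3-formyl-7-oxabicyclo[2.2.1]hept-5-en-2-yl benzoate
Product: 9 (1S,6R)-2-formyl-6-[(triethylsilyl)oxy]cyclohexa-2,4-dien-1-yl benzoate, via triethylsilyl enol ether 8 (not isolated)
Conditions: TESOTf (1.3 equiv), Et3N (2.5 equiv), CH2Cl2, −78 → −20 °C; pH 7 phosphate buffer
Reagents that add atoms: triethylsilyl trifluoromethanesulfonate, CC[Si](CC)(CC)OS(=O)(=O)C(F)(F)F
Why: Soft enolisation gives silyl enol ether 8; silyl transfer to the bridge oxygen and electron push from the enol ether then break C6–O (silyl triflate/amine-induced β-elimination, a retro-oxa-Michael opening of a 7-oxanorbornene carbonyl compound), which relieves the bicyclic strain and delivers O3 directly as its silyl ether, so that no alkoxide ever sits beside the cis benzoate. Loss of benzoate from C2 would create a more strained 7-oxanorbornadiene and should be slower; C2 and C3 are not touched.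

Step 5
Reactants: 9 (1S,6R)-2-formyl-6-[(triethylsilyl)oxy]cyclohexa-2,4-dien-1-yl benzoate
Product: 10 (1S,6R)-2-(hydroxymethyl)-6-[(triethylsilyl)oxy]cyclohexa-2,4-dien-1-ol
Conditions: i-Bu2AlH (4.5 equiv), CH2Cl2, −78 °C; aq. potassium sodium tartrate
Reagents that add atoms: none
Why: One hydride reagent performs the 1,2-reduction of the dienal and the reductive cleavage of the benzoate (aluminium hydride reduction), unveiling O2–H exactly where it is needed to direct the next step. The low temperature and the near-neutral tartrate work-up protect the acid-sensitive diene diol and the silyl ether.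

Step 6
Reactants: 10 (1S,6R)-2-(hydroxymethyl)-6-[(triethylsilyl)oxy]cyclohexa-2,4-dien-1-ol
Product: 11 (1R,2R,3R,6S)-1-(hydroxymethyl)-3-[(triethylsilyl)oxy]-7-oxabicyclo[4.1.0]hept-4-en-2-ol
Conditions: VO(acac)2 (5 mol %), t-BuOOH (1.3 equiv, in decane), CH2Cl2, 0 °C
Reagents that add atoms: tert-butyl hydroperoxide, CC(C)(C)OO
Why: Hydroxyl-directed vanadium-catalysed epoxidation: the ring C2 alkoxide, supported by chelation of the C7 alkoxide to the same metal, hands the peroxide oxygen to C1=C6 on its own face, which sets C1 and C6 with the oxirane cis to O2 and O3. C4=C5 has no free allylic hydroxyl and is left alone. (The descriptor at C1 reads R here and S in 12 and 13 only because the CIP ranking changes with the substituent on O2.)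

Step 7
Reactants: 11 (1R,2R,3R,6S)-1-(hydroxymethyl)-3-[(triethylsilyl)oxy]-7-oxabicyclo[4.1.0]hept-4-en-2-ol; 4 benzoyl chloride
Product: 12 [(1S,2R,3R,6S)-2-(benzoyloxy)-3-[(triethylsilyl)oxy]-7-oxabicyclo[4.1.0]hept-4-en-1-yl]methyl benzoate
Conditions: BzCl (3 equiv), pyridine, DMAP (10 mol %), CH2Cl2, 0 °C → rt
Reagents that add atoms: benzoyl chloride (compound 4), O=C(Cl)c1ccccc1
Why: DMAP-catalysed acylation of the primary O7–H and the hindered secondary O2–H installs both benzoates at once. The weakly basic medium generates no alkoxide, so epoxide migration is not expected and no stereocentre is touched.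

Step 8
Reactants: 12 [(1S,2R,3R,6S)-2-(benzoyloxy)-3-[(triethylsilyl)oxy]-7-oxabicyclo[4.1.0]hept-4-en-1-yl]methyl benzoate
Product: 13 [(1S,2R,3R,6S)-2-(benzoyloxy)-3-hydroxy-7-oxabicyclo[4.1.0]hept-4-en-1-yl]methyl benzoate
Conditions: HF·pyridine, pyridine, THF, 0 °C
Reagents that add atoms: none
Why: Fluoride-assisted cleavage of the secondary triethylsilyl ether under buffered, mildly acidic conditions (desilylation). No alkoxide is formed, so a benzoyl shift from O2 to O3 is suppressed, and the pyridine buffer spares the vinyl oxirane.

## Compound list

1 | 1,1,3,3-tetramethoxypropane | COC(OC)CC(OC)OC | starting material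
2 | malonaldehyde (propanedial), formed in the flask | O=CCC=O | intermediate
3 | sodium (E)-3-oxoprop-1-en-1-olate (sodium malonaldehyde enolate) | [Na+].[O-]/C=C/C=O | intermediate
4 | benzoyl chloride | O=C(Cl)c1ccccc1 | starting material
5 | (E)-3-(benzoyloxy)acrolein | O=C/C=C/OC(=O)c1ccccc1 | intermediate
6 | furan | c1ccoc1 | starting material
7 | (1R,2S,3R,4S)-3-formyl-7-oxabicyclo[2.2.1]hept-5-en-2-yl benzoate (endo-formyl, exo-benzoyloxy) | O=C[C@H]1[C@H](OC(=O)c2ccccc2)[C@H]2C=C[C@@H]1O2 | intermediate
8 | triethylsilyl enol ether of 7, formed in the flask (ring stereocentres as in 7; enol ether geometry not controlled, both isomers converge) | CC[Si](CC)(CC)OC=C1[C@H](OC(=O)c2ccccc2)[C@H]2C=C[C@@H]1O2 | intermediate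
9 | (1S,6R)-2-formyl-6-[(triethylsilyl)oxy]cyclohexa-2,4-dien-1-yl benzoate | O=CC1=CC=C[C@@H](O[Si](CC)(CC)CC)[C@H]1OC(=O)c1ccccc1 | intermediate
10 | (1S,6R)-2-(hydroxymethyl)-6-[(triethylsilyl)oxy]cyclohexa-2,4-dien-1-ol | OCC1=CC=C[C@@H](O[Si](CC)(CC)CC)[C@H]1O | intermediate
11 | (1R,2R,3R,6S)-1-(hydroxymethyl)-3-[(triethylsilyl)oxy]-7-oxabicyclo[4.1.0]hept-4-en-2-ol | OC[C@]12O[C@H]1C=C[C@@H](O[Si](CC)(CC)CC)[C@H]2O | intermediate
12 | [(1S,2R,3R,6S)-2-(benzoyloxy)-3-[(triethylsilyl)oxy]-7-oxabicyclo[4.1.0]hept-4-en-1-yl]methyl benzoate | O=C(OC[C@]12O[C@H]1C=C[C@@H](O[Si](CC)(CC)CC)[C@H]2OC(=O)c1ccccc1)c1ccccc1 | intermediate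
13 | [(1S,2R,3R,6S)-2-(benzoyloxy)-3-hydroxy-7-oxabicyclo[4.1.0]hept-4-en-1-yl]methyl benzoate | O=C(OC[C@]12O[C@H]1C=C[C@@H](O)[C@H]2OC(=O)c1ccccc1)c1ccccc1 | target

## Step count and least certain steps

Total: 8 steps. Longest linear sequence: 8 steps (1 to 13).

Step 3 (key step). Most likely to go wrong: furan may attack the acyloxy-bearing carbon in a Friedel–Crafts-type addition–elimination instead of cycloadding; conversion may stall because furan is a poor diene; the adduct may revert or lose endo selectivity on warming; and facial discrimination may be weaker for an enal without an α-substituent, since one-point binding to boron leaves two possible binding modes. Fallback (from 5 and 6, back at 7): move to a two-point-binding imide dienophile and a chelating copper Lewis acid.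
- 5 is oxidised (NaClO2, NaH2PO4, 2-methyl-2-butene, t-BuOH/H2O) to (E)-3-(benzoyloxy)acrylic acid F1.
- PivCl/Et3N converts F1 in the flask into (E)-3-(benzoyloxy)acrylic pivalic anhydride F2, which acylates oxazolidin-2-one (LiCl, THF) to give 3-[(E)-3-(benzoyloxy)acryloyl]-1,3-oxazolidin-2-one F3.
- F3 and 6 undergo the same cycloaddition under the Cu(SbF6)2 complex of 2,2′-isopropylidenebis[(4S)-4-tert-butyl-2-oxazoline] (CH2Cl2, −78 °C; the ligand enantiomer is the one that the square-planar chelate model predicts to leave the Cα-Re face open) to give the endo imide adduct (1R,2S,3R,4S)-3-[(2-oxo-1,3-oxazolidin-3-yl)carbonyl]-7-oxabicyclo[2.2.1]hept-5-en-2-yl benzoate F4.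
- NaBH4 in THF/H2O at 0 °C cleaves the imide to (1R,2S,3R,4S)-3-(hydroxymethyl)-7-oxabicyclo[2.2.1]hept-5-en-2-yl benzoate F5.
- Dess–Martin periodinane (NaHCO3, CH2Cl2, 0 °C) returns 7.

Step 4. Most likely to go wrong: β-loss of the C2 benzoate instead of bridge cleavage, because the carboxylate is intrinsically the better leaving group; over-enolisation of the dienal followed by aromatisation with loss of benzoic acid; and cycloreversion if 7 or 8 is allowed to warm before it opens. Fallback (from 7, back at 9): change the mode of activation from silyl triflate/enol ether to covalent amine catalysis under buffered conditions.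
- Dibenzylammonium trifluoroacetate (20 mol %) in CH2Cl2 at 0 °C forms the enamine at C1, which expels the hydrogen-bonded bridge oxygen (general acid assistance favours the poorer leaving group). Hydrolysis of the resulting iminium ion gives (1S,6R)-2-formyl-6-hydroxycyclohexa-2,4-dien-1-yl benzoate F6 without an alkoxide stage.
- F6 is silylated at once (TESOTf, 2,6-lutidine, CH2Cl2, −78 °C) to 9.

Step 6. Most likely to go wrong: erosion of facial selectivity, because the primary C7 hydroxyl also binds vanadium and can deliver oxygen to the less hindered lower face; aromatisation of the diene diol under the Lewis-acidic catalyst; and some over-oxidation. Fallback (from 10, back at 12): remove the competing director and acylate in two stages.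
- Selective benzoylation of the primary hydroxyl (BzCl, 2,4,6-collidine, CH2Cl2, −40 °C) gives [(5R,6S)-6-hydroxy-5-[(triethylsilyl)oxy]cyclohexa-1,3-dien-1-yl]methyl benzoate F7.
- VO(acac)2/t-BuOOH epoxidation, now steered by O2–H alone, gives [(1R,2R,3R,6S)-2-hydroxy-3-[(triethylsilyl)oxy]-7-oxabicyclo[4.1.0]hept-4-en-1-yl]methyl benzoate F8.
- Benzoylation of O2–H (BzCl, pyridine, DMAP) gives 12.

## Further compounds

F1 | step 3 | (E)-3-(benzoyloxy)acrylic acid | O=C(O)/C=C/OC(=O)c1ccccc1
F2 | step 3 | (E)-3-(benzoyloxy)acrylic pivalic anhydride | CC(C)(C)C(=O)OC(=O)/C=C/OC(=O)c1ccccc1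
F3 | step 3 | 3-[(E)-3-(benzoyloxy)acryloyl]-1,3-oxazolidin-2-one | O=C(/C=C/OC(=O)c1ccccc1)N1CCOC1=O
F4 | step 3 | (1R,2S,3R,4S)-3-[(2-oxo-1,3-oxazolidin-3-yl)carbonyl]-7-oxabicyclo[2.2.1]hept-5-en-2-yl benzoate | O=C([C@H]1[C@H](OC(=O)c2ccccc2)[C@H]2C=C[C@@H]1O2)N1CCOC1=O
F5 | step 3 | (1R,2S,3R,4S)-3-(hydroxymethyl)-7-oxabicyclo[2.2.1]hept-5-en-2-yl benzoate | OC[C@H]1[C@H](OC(=O)c2ccccc2)[C@H]2C=C[C@@H]1O2
F6 | step 4 | (1S,6R)-2-formyl-6-hydroxycyclohexa-2,4-dien-1-yl benzoate | O=CC1=CC=C[C@@H](O)[C@H]1OC(=O)c1ccccc1
F7 | step 6 | [(5R,6S)-6-hydroxy-5-[(triethylsilyl)oxy]cyclohexa-1,3-dien-1-yl]methyl benzoate | O=C(OCC1=CC=C[C@@H](O[Si](CC)(CC)CC)[C@H]1O)c1ccccc1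
F8 | step 6 | [(1R,2R,3R,6S)-2-hydroxy-3-[(triethylsilyl)oxy]-7-oxabicyclo[4.1.0]hept-4-en-1-yl]methyl benzoate | O=C(OC[C@]12O[C@H]1C=C[C@@H](O[Si](CC)(CC)CC)[C@H]2O)c1ccccc1
A1 | alternative 1 | 1-[(2Z)-4-[(tert-butyldimethylsilyl)oxy]-4-(2,2-dimethyl-5-oxo-1,3-dioxan-4-yl)but-2-en-1-yl]thiolan-1-ium bromide, C2 and C3 configured as in 13 | CC1(C)OCC(=O)[C@@H]([C@H](O[Si](C)(C)C(C)(C)C)/C=C\C[S+]2CCCC2)O1.[Br-]
A2 | alternative 1 | epoxycyclohexene with C7/C2 acetonide and C3 tert-butyldimethylsilyl ether | CC1(C)OC[C@]23O[C@H]2C=C[C@@H](O[Si](C)(C)C(C)(C)C)[C@H]3O1
A3 | alternative 2 | methyl 2-oxo-2H-pyran-3-carboxylate | COC(=O)C1=CC=COC1=O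
A4 | alternative 2 | 2,2-dimethyl-1,3-dioxole | CC1(C)OC=CO1
A5 | alternative 2 | methyl cis-5,6-(isopropylidenedioxy)cyclohexa-1,3-diene-1-carboxylate | COC(=O)C1=CC=C[C@H]2OC(C)(C)O[C@@H]12
A6 | alternative 3 | (3R,4S,5R)-shikimic acid | O=C(O)C1=C[C@@H](O)[C@@H](O)[C@H](O)C1
A7 | alternative 3 | [4,5-bis[(tert-butyldimethylsilyl)oxy]-3-hydroxycyclohex-1-en-1-yl]methyl benzoate of the 3-epi-shikimate series (3,4-trans, 4,5-trans) | O=C(OCC1=C[C@H](O)[C@@H](O[Si](C)(C)C(C)(C)C)[C@H](O[Si](C)(C)C(C)(C)C)C1)c1ccccc1
A8 | alternative 3 | 1,6-epoxy-2,3-diol with the 4,5-diol silylated and C7 benzoylated | O=C(OC[C@]12O[C@H]1[C@@H](O[Si](C)(C)C(C)(C)C)[C@H](O[Si](C)(C)C(C)(C)C)[C@@H](O)[C@H]2O)c1ccccc1
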